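## Retrosynthetic overview

1. Manumycin G ⇒ racemic p-quinol. The C5–C6 oxirane is added last by an OH-directed, cinchona-controlled nucleophilic epoxidation that also resolves C4.
2. p-Quinol ⇒ flat, achiral 2-acylamino-4-trienylphenol. The tertiary C4–O bond comes from O2 by coupling of a phenoxyl radical with cobalt superoxo (dearomatisation, key step).
3. Phenol ⇒ aryl iodide + terminal trienamide (Heck, C4–C1'). Upper chain ⇒ dienamide + (E)-vinyl iodide (Heck, acyl C5–C6).
4. Amides: 2-aminophenol + pentadienoic acid. Also 2-amino-3-hydroxycyclopentenone (from cyclopentane-1,3-dione) + heptatrienoic acid (from pentadienal + malonic acid).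
5. Ring order: both carbocycles are bought, and the arene becomes the cyclohexenone on dearomatisation. The oxirane is the only ring formed, in the last step.

Assumption: 1, 5 and 9 are catalogue items (BHT-stabilised); locants follow the target's cyclohexenone numbering (C1 ketone, C2 N-bearing carbon, C4 carbinol, C1' first carbon of the lower chain).

## Route

Step 1
Reactants: 1 3-methylbut-1-yne
Product: 3 (E)-1-iodo-3-methylbut-1-ene, via (E)-(3-methylbut-1-en-1-yl)zirconocene chloride 2 (not isolated)
Conditions: Cp2Zr(H)Cl, CH2Cl2, rt; then I2, 0 °C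
Reagents that add atoms: iodine, II; Schwartz reagent, [H][Zr](Cl)(C1C=CC=C1)C1C=CC=C1 (its Zr fragment stays only in 2)
Why: Schwartz hydrozirconation adds syn with Zr at the terminal carbon, and iodinolysis of the C–Zr bond proceeds with retention, so only the E-vinyl iodide forms.

Step 2
Reactants: 4 2-aminophenol; 5 (2E)-penta-2,4-dienoic acid
Product: 6 (2E)-N-(2-hydroxyphenyl)penta-2,4-dienamide
Conditions: DIC, HOBt (cat.), THF, 0 °C → rt
Reagents that add atoms: none
Why: In this carbodiimide amide coupling the aniline nitrogen is far more nucleophilic than the phenol oxygen, so acylation is N-selective and the diene is untouched at this temperature.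

Step 3
Reactants: 6 (2E)-N-(2-hydroxyphenyl)penta-2,4-dienamide; 3 (E)-1-iodo-3-methylbut-1-ene
Product: 7 (2E,4E,6E)-N-(2-hydroxyphenyl)-8-methylnona-2,4,6-trienamide
Conditions: Pd(OAc)2 (5 mol %), Bu4NCl, NaHCO3, DMF, rt, dark
Reagents that add atoms: none
Why: In this Mizoroki–Heck vinylation (Jeffery conditions) the alkenyl-Pd adds to the free terminal CH2 of the dienamide and syn β-hydride elimination gives the new E-alkene, with the E geometry of 3 retained.

Step 4
Reactants: 7 (2E,4E,6E)-N-(2-hydroxyphenyl)-8-methylnona-2,4,6-trienamide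
Product: 8 (2E,4E,6E)-N-(2-hydroxy-5-iodophenyl)-8-methylnona-2,4,6-trienamide
Conditions: NIS (1.0 equiv), TFA (cat.), MeCN, −10 °C, dark
Reagents that add atoms: N-iodosuccinimide, O=C1CCC(=O)N1I
Why: In this electrophilic aromatic iodination the OH is the strongest donor and its para position is free, while the acceptor-conjugated trienamide is much less nucleophilic than the amidophenol ring.

Step 5
Reactants: 9 (2E)-penta-2,4-dienal; 10 malonic acid
Product: 12 (2E,4E)-hepta-2,4,6-trienoic acid, via 2-[(2E)-penta-2,4-dien-1-ylidene]malonic acid 11 (not isolated)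
Conditions: pyridine, piperidine (cat.), BHT (trace), 60 °C
Reagents that add atoms: none
Why: In this Knoevenagel–Doebner condensation the alkylidene malonic acid decarboxylates in pyridine to the thermodynamically favoured 2E acid.

Step 6
Reactants: 13 cyclopentane-1,3-dione
Product: 14 3-hydroxy-2-nitrocyclopent-2-en-1-one (enol of 2-nitrocyclopentane-1,3-dione)
Conditions: fuming HNO3, CH2Cl2–AcOH, 0 °C
Reagents that add atoms: nitric acid, O[N+](=O)[O-]
Why: Electrophilic nitration attacks C2 of the enol, the only nucleophilic carbon of the 1,3-dione.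

Step 7
Reactants: 14 3-hydroxy-2-nitrocyclopent-2-en-1-one
Product: 15 2-amino-3-hydroxycyclopent-2-en-1-one hydrochloride
Conditions: H2 (1 atm), 10 % Pd/C, HCl, MeOH, rt
Reagents that add atoms: hydrogen chloride, Cl
Why: Catalytic hydrogenation reduces the nitro group, and trapping the amine as its hydrochloride prevents self-condensation of the amino-dione.

Step 8
Reactants: 12 (2E,4E)-hepta-2,4,6-trienoic acid; 15 2-amino-3-hydroxycyclopent-2-en-1-one hydrochloride
Product: 16 (2E,4E)-N-(2-hydroxy-5-oxocyclopent-1-en-1-yl)hepta-2,4,6-trienamide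
Conditions: DIC, HOAt, NaHCO3, DMF, 0 °C → rt, dark
Reagents that add atoms: none
Why: In this active-ester amide coupling any O-acylation of the enol is corrected by O→N acyl shift to the more stable, hydrogen-bonded vinylogous imide.

Step 9
Reactants: 8 (2E,4E,6E)-N-(2-hydroxy-5-iodophenyl)-8-methylnona-2,4,6-trienamide; 16 (2E,4E)-N-(2-hydroxy-5-oxocyclopent-1-en-1-yl)hepta-2,4,6-trienamide
Product: 17 (2E,4E,6E)-N-[2-hydroxy-5-[(1E,3E,5E)-7-[(2-hydroxy-5-oxocyclopent-1-en-1-yl)amino]-7-oxohepta-1,3,5-trien-1-yl]phenyl]-8-methylnona-2,4,6-trienamide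
Conditions: Pd(OAc)2 (5 mol %), P(o-tol)3, Bu4NCl, NaHCO3, DMF, 50 °C, dark; mild acidic work-up
Reagents that add atoms: none
Why: In this Mizoroki–Heck arylation the aryl-Pd inserts only at the terminal CH2 of 16 (all other alkenes are internal) and β-hydride elimination gives the E C1'=C2' bond.

Step 10
Reactants: 17 the 2-acylamino-4-trienylphenol from step 9
Product: 20 rac-(2E,4E,6E)-N-[3-hydroxy-3-[(1E,3E,5E)-7-[(2-hydroxy-5-oxocyclopent-1-en-1-yl)amino]-7-oxohepta-1,3,5-trien-1-yl]-6-oxocyclohexa-1,4-dien-1-yl]-8-methylnona-2,4,6-trienamide (p-quinol), via aryloxyl (phenoxyl) radical 18 (not isolated), via 4-hydroperoxy-cyclohexadienone 19 (not isolated)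
Conditions: Co(salen) (15 mol %), pyridine (15 mol %), O2 (1 atm), DMF, 20 °C, dark; then Me2S, 0 °C
Reagents that add atoms: dioxygen, O=O
Why: Proposed new method: Co(III)–superoxo formed from Co(salen) and O2 abstracts the weak phenolic O–H to give the hydrogen-bonded, delocalised radical 18, which a second Co(III)–OO• captures by radical–radical C–O coupling at the para carbon C4, the only high-spin site whose adduct is a stable cross-conjugated dienone with both trienamides intact (adducts at C2', C4' or C6' would be quinone-methide peroxides with weak C–OO bonds that dissociate again), protonolysis then gives 19 and Me2S reduces it to 20, with C4 formed racemic; the closest known reaction types are the salcomine oxidation of phenols to p-quinones and the Co(Schiff base)/O2 conversion of 4-substituted 2,6-di-tert-butylphenols into p-quinols.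

Step 11
Reactants: 20 racemic p-quinol
Product: 21 manumycin G, (2E,4E,6E)-N-[(1S,5S,6R)-5-hydroxy-5-[(1E,3E,5E)-7-[(2-hydroxy-5-oxocyclopent-1-en-1-yl)amino]-7-oxohepta-1,3,5-trien-1-yl]-2-oxo-7-oxabicyclo[4.1.0]hept-3-en-3-yl]-8-methylnona-2,4,6-trienamide (OH and oxirane O on the same face)
Conditions: t-BuOOH (0.55 equiv), N-benzylcinchonidinium chloride (1.2 equiv), 1 M aq NaOH (1.3 equiv), toluene–CH2Cl2, 0 °C, stopped near 50 % conversion; cold 1 M HCl to pH 4
Reagents that add atoms: tert-butyl hydroperoxide, CC(C)(C)OO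
Why: Proposed new method: this is a Weitz–Scheffer nucleophilic epoxidation under cinchona-ammonium ion-pair (Wynberg-type phase-transfer) control, run as a kinetic resolution, in which t-BuOO− adds only to C5 of the unsubstituted enone (C3 is deactivated by the enamide nitrogen, the trienamides are far weaker acceptors, the cyclopentenolate is a spectator anion) from the face syn to the C4–OH that hydrogen-bonds the peroxide, the enolate closes the oxirane with loss of t-BuO−, and because the chiral cation is expected to favour the enone face that is the OH face only in (R)-20 (same spatial arrangement at C4 as 4S in 21, the descriptor changes with the CIP ranking) that enantiomer is consumed while mismatched (S)-20 stays behind, which fixes C4 by selection and creates C5 (R) and C6 (S); the closest known reactions are the syn-selective alkaline epoxidation of p-quinols and the enantioface-selective t-BuOOH/NaOH/N-benzylcinchonidinium epoxidation of 2-acylamino-cyclohexadienone monoketals.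

## Compound list

1 | 3-methylbut-1-yne | CC(C)C#C | starting material
2 | (E)-(3-methylbut-1-en-1-yl)zirconocene chloride | CC(C)/C=C/[Zr](Cl)(C1C=CC=C1)C1C=CC=C1 | intermediate
3 | (E)-1-iodo-3-methylbut-1-ene | CC(C)/C=C/I | intermediate
4 | 2-aminophenol | Nc1ccccc1O | starting material
5 | (2E)-penta-2,4-dienoic acid | C=C/C=C/C(=O)O | starting material
6 | (2E)-N-(2-hydroxyphenyl)penta-2,4-dienamide | C=C/C=C/C(=O)Nc1ccccc1O | intermediate
7 | (2E,4E,6E)-N-(2-hydroxyphenyl)-8-methylnona-2,4,6-trienamide | CC(C)/C=C/C=C/C=C/C(=O)Nc1ccccc1O | intermediate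
8 | (2E,4E,6E)-N-(2-hydroxy-5-iodophenyl)-8-methylnona-2,4,6-trienamide | CC(C)/C=C/C=C/C=C/C(=O)Nc1cc(I)ccc1O | intermediate
9 | (2E)-penta-2,4-dienal | C=C/C=C/C=O | starting material
10 | malonic acid | O=C(O)CC(=O)O | starting material
11 | 2-[(2E)-penta-2,4-dien-1-ylidene]malonic acid | C=C/C=C/C=C(C(=O)O)C(=O)O | intermediate
12 | (2E,4E)-hepta-2,4,6-trienoic acid | C=C/C=C/C=C/C(=O)O | intermediate
13 | cyclopentane-1,3-dione | O=C1CCC(=O)C1 | starting material
14 | 3-hydroxy-2-nitrocyclopent-2-en-1-one | O=C1CCC(O)=C1[N+](=O)[O-] | intermediate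
15 | 2-amino-3-hydroxycyclopent-2-en-1-one hydrochloride | NC1=C(O)CCC1=O.Cl | intermediate
16 | (2E,4E)-N-(2-hydroxy-5-oxocyclopent-1-en-1-yl)hepta-2,4,6-trienamide | C=C/C=C/C=C/C(=O)NC1=C(O)CCC1=O | intermediate
17 | 2-acylamino-4-trienylphenol (aromatic deoxy precursor) | CC(C)/C=C/C=C/C=C/C(=O)Nc1cc(/C=C/C=C/C=C/C(=O)NC2=C(O)CCC2=O)ccc1O | intermediate
18 | aryloxyl (phenoxyl) radical | CC(C)/C=C/C=C/C=C/C(=O)Nc1cc(/C=C/C=C/C=C/C(=O)NC2=C(O)CCC2=O)ccc1[O] | intermediate
19 | rac-4-hydroperoxy-cyclohexadienone | CC(C)/C=C/C=C/C=C/C(=O)NC1=CC(OO)(/C=C/C=C/C=C/C(=O)NC2=C(O)CCC2=O)C=CC1=O | intermediate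
20 | rac-p-quinol | CC(C)/C=C/C=C/C=C/C(=O)NC1=CC(O)(/C=C/C=C/C=C/C(=O)NC2=C(O)CCC2=O)C=CC1=O | intermediate
21 | manumycin G | CC(C)/C=C/C=C/C=C/C(=O)NC1=C[C@@](O)(/C=C/C=C/C=C/C(=O)NC2=C(O)CCC2=O)[C@@H]2O[C@@H]2C1=O | target

## Step count and weak points

Total step count: 11. Longest linear sequence: 6 (steps 2, 3, 4, 9, 10, 11; the branches through steps 1 and 6–8 are equally long).

**Step 10.** The oxygen radical may couple at C6 (giving an o-quinone) or on the chain. Radical 18 may also dimerise, or the polyenes may autoxidise. The fallback sets out from 17 and comes back at 20. It drops the aerobic oxidation and dearomatises by two-electron iodine(III) chemistry: PhI(OAc)2 or PhI(OCOCF3)2 in MeCN–H2O at 0 °C. Water attacks C4 of the aryloxy-iodane, as is practised on 4-hydroxycinnamates and 4'-hydroxyflavones. New compounds on this way: none F0.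

**Step 11.** The selectivity factor and the sense of induction are unproven. The yield cannot exceed 50 %, and the product is base-sensitive. The fallback sets out from 20 and comes back at 21. It gives up catalyst control and epoxidises all of the racemate with t-BuOOH and DBU in CH2Cl2 at 0 °C, which is substrate-controlled and syn to OH. This gives a 1:1 mixture of 21 and ent-manumycin G F1. The two are then separated by preparative HPLC or SFC on an amylose-type chiral phase.

**Step 9.** The terminal triene 16 may polymerise or dimerise before it couples. The fallback sets out from 8, 5 and 15 and comes back at 17, and it never makes a terminal triene.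
- A boron-retentive Heck reaction of 8 with vinylboronic acid pinacol ester (Pd(OAc)2, PPh3, Et3N, toluene, 80 °C) gives (2E,4E,6E)-N-[2-hydroxy-5-[(E)-2-(4,4,5,5-tetramethyl-1,3,2-dioxaborolan-2-yl)ethenyl]phenyl]-8-methylnona-2,4,6-trienamide F2.
- Acid 5 is coupled with 15 (DIC, HOAt, NaHCO3) to give (2E)-N-(2-hydroxy-5-oxocyclopent-1-en-1-yl)penta-2,4-dienamide F3.
- An oxidative boron-Heck reaction of F2 with F3 (Pd(OAc)2, 2,9-dimethylphenanthroline, O2, DMA, rt) then closes the triene to 17.

## Further compounds

F0 | step 10 | none | none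
F1 | step 11 | ent-manumycin G | CC(C)/C=C/C=C/C=C/C(=O)NC1=C[C@](O)(/C=C/C=C/C=C/C(=O)NC2=C(O)CCC2=O)[C@H]2O[C@H]2C1=O
F2 | step 9 | (2E,4E,6E)-N-[2-hydroxy-5-[(E)-2-(4,4,5,5-tetramethyl-1,3,2-dioxaborolan-2-yl)ethenyl]phenyl]-8-methylnona-2,4,6-trienamide | CC(C)/C=C/C=C/C=C/C(=O)Nc1cc(/C=C/B2OC(C)(C)C(C)(C)O2)ccc1O
F3 | step 9 | (2E)-N-(2-hydroxy-5-oxocyclopent-1-en-1-yl)penta-2,4-dienamide | C=C/C=C/C(=O)NC1=C(O)CCC1=O
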